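(The rate constants are assumed; the run is a simulation.)

A small charge of starting complex, 0.60 M, stands under gas held at 160 mM, and I want the state of this flask at 2.5 h.

    starting complex + incoming ligand ⇌ leaving ligand + complex with one exchanged (K1 = 3.9, k1 = 0.0351 M⁻¹ s⁻¹)
    complex with one exchanged + incoming ligand ⇌ leaving ligand + complex with two exchanged (K2 = 4.21, k2 = 0.0146 M⁻¹ s⁻¹)
    complex with two exchanged + incoming ligand ⇌ leaving ligand + complex with three exchanged (K3 = 1.6, k3 = 0.0489 M⁻¹ s⁻¹)
    crystals ⇌ leaving ligand, rate k4*(cs4 - [leaving ligand]) while solid is left; crystals form when [leaving ligand] > cs4 (cs4 = 0.28 M, k4 = 0.0413 s⁻¹)
    gas ⇌ incoming ligand, rate k5*(csat - [incoming ligand]) (k5 = 0.137 s⁻¹, csat = 160 mM)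
    complex with two exchanged ⇌ isomer of the product (K6 = 0.59, k6 = 8.36 × 10⁻⁴ s⁻¹)

starting complex 0.60 M; gas 160 mM (held); time 2.5 h

- leaving ligand is meant together with its crystals
- solid, in amounts per volume of the solution: crystals
- at the start none of incoming ligand is dissolved
- the reaction counts as stopped when no species that holds the starting complex changes by six tenths of a point or more over the second half of the time
- run time (flask): 2.5 h

- the state of affairs at 2.5 h: stopped, and by what, or still going (forward and back rates have come level / all of the starting complex has reacted / it is still moving)
- share of the starting complex used up at 2.5 h
- complex with two exchanged at 2.5 h, in percent of the starting complex charged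
- complex with three exchanged at 2.5 h, in percent of the starting complex charged
- isomer of the product at 2.5 h, in percent of the starting complex charged
- amount of complex with two exchanged if the flask were left three thousand times as long, in percent of the starting complex charged

I begin with the two ligand levels. The gas transfer has a half-life of 0.0843 min and the crystals exchange with a half-life of 0.280 min. Both are shorter than the 0.55 min half-life of incoming ligand by the first exchange, forward rate alone at the charged concentrations, so I take [incoming ligand] as 160 mM and, once crystals have formed and while they last, [leaving ligand] as 0.28 M.

What this leaves free is the ligand ratio, [incoming ligand] over [leaving ligand], 0.571. At level rates, each exchange multiplies the amount on the rung below by its equilibrium constant times this ratio, while the isomer step multiplies by its constant with no ratio.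

With starting complex as one, the weights are 2.23 for one exchanged, 5.36 for two exchanged, 4.90 for three exchanged and 3.16 for the isomer, summing to 16.7. That gives conversion 94.0%, two exchanged 32.1%, three exchanged 29.3% and isomer 18.9%. The leaving ligand released comes to 1.22 M, more than dissolves, so in this reckoning crystals are present at level rates.

The second exchange, pseudo-first-order at held [incoming ligand], has a forward half-life of 0.0824 h, and the isomer step relaxes with 0.0855 h. Both are short against 2.5 h, so I expect level rates and the same 32.1% of two exchanged after long standing.

The forecast says forward and back rates have come level, with conversion 94%, two exchanged 32.2%, three exchanged 29.4%, isomer 19% and two exchanged after long standing 32.2%, on the ground that “the system reaches equilibrium”.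

The simulation gives forward and back rates have come level, with conversion 94.0%, two exchanged 32.2%, three exchanged 29.4%, isomer 19.0% and two exchanged after long standing 32.2%.

At 2.5 h this flask reads [incoming ligand] 0.160 M and [leaving ligand] 0.280 M, a ratio of 0.571. The neighbouring flask, read at 40 min, has [incoming ligand] 0.160 M and [leaving ligand] 0.281 M, a ratio of 0.569. The ratio predicts three exchanged over two exchanged as 0.914, and that flask reads 0.906. Its isomer over two exchanged reads 0.536, below the constant 0.59, with isomer at 17.1%.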